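**Plan**

- Feature used: in the chroman (O1, C2, C3, C4, C4a, C5–C8, C8a; side chain C1'–C8' outward from C2) the tertiary ether carbon C2 is the Markovnikov end of an E-trisubstituted alkene of a farnesyl-type chain lying ortho to the phenol oxygen on C8a, the array that protonation-initiated prenylphenol cyclases close.
- Retrosynthesis cuts, in this order: O1–C2 (pyran ring opened to the open-chain farnesyl orcinol ester), the two phenol acetals, the C7'=C8' enoate alkene (aldehyde plus phosphonate), and the aryl–CH2 bond C4a–C4 (aryl bromide plus epoxyfarnesyl bromide).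
- Forward: farnesol becomes its terminal epoxide and allylic bromide, and orcinol becomes a bis-MOM aryl bromide. The arylcopper and the bromide are joined, the epoxide is cleaved to the aldehyde, the Z-enoate is installed, the phenols are freed, and the pyran ring, the only ring made, closes last.
- Stereochemistry: both E-alkenes are those of (2E,6E)-farnesol and are never touched, the Z-enoate comes from the Still–Gennari olefination, and the single stereocentre C2 (R) is set in the last step by the enzyme pocket.

Key step: step 11

Assumption: the carbon that carries bromine and then the epoxide oxygen is racemic from step 2 onward and is excised in step 8, so it is left uncontrolled; anhydrous orcinol is used.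

**Route**

Step 1
Reactants: 1 (2E,6E)-farnesol
Product: 2 (2E,6E)-farnesyl acetate
Conditions: Ac2O, pyridine, DMAP (4-dimethylaminopyridine, cat.), CH2Cl2, 0 °C to rt
Reagents that add atoms: acetic anhydride, CC(=O)OC(C)=O
Why: DMAP-catalysed O-acylation of the primary allylic alcohol; the acetate withdraws electron density from the C2=C3 alkene and so steers the next step to the far end of the chain.

Step 2
Reactants: 2 (2E,6E)-farnesyl acetate
Product: 3 (2E,6E)-10-bromo-11-hydroxy-3,7,11-trimethyldodeca-2,6-dien-1-yl acetate (racemic)
Conditions: NBS (1.05 equiv), THF/H2O, 0 °C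
Reagents that add atoms: N-bromosuccinimide, O=C1CCC(=O)N1Br; water, O
Why: Terminal-selective bromohydrin formation: in aqueous THF the coiled polyene exposes its terminal alkene, water opens the bromonium ion at the tertiary carbon (Markovnikov) and the allylic acetate deactivates the 2,3-alkene; the new stereocentre is racemic and is removed in step 8.

Step 3
Reactants: 3 bromohydrin acetate
Product: 5 (2E,6E)-10,11-epoxyfarnesol (racemic), via epoxyfarnesyl acetate 4 (not isolated)
Conditions: K2CO3 (2.5 equiv), MeOH, rt
Reagents that add atoms: none
Why: Intramolecular Williamson etherification of the bromohydrin closes the oxirane, and carbonate-catalysed transesterification with methanol removes the acetate in the same flask.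

Step 4
Reactants: 5 (2E,6E)-10,11-epoxyfarnesol
Product: 7 (2E,6E)-10,11-epoxyfarnesyl bromide (racemic), via epoxyfarnesyl mesylate 6 (not isolated)
Conditions: MsCl, Et3N, THF, −45 °C; then LiBr, THF, 0 °C; used crude
Reagents that add atoms: lithium bromide, [Li+].[Br-]
Why: Mesylation followed by SN2 displacement with bromide (Finkelstein-type) at the primary allylic carbon below 0 °C should keep the E-alkene and the acid-sensitive epoxide intact.

Step 5
Reactants: 8 orcinol (5-methylbenzene-1,3-diol)
Product: 9 1,3-bis(methoxymethoxy)-5-methylbenzene
Conditions: MOMCl (2.6 equiv), iPr2NEt, CH2Cl2, 0 °C to rt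
Reagents that add atoms: chloromethyl methyl ether, COCCl
Why: Williamson-type O-alkylation of both phenols gives acetals that withstand organolithium and organocopper reagents and add no stereocentre.

Step 6
Reactants: 9 1,3-bis(methoxymethoxy)-5-methylbenzene
Product: 10 1-bromo-2,4-bis(methoxymethoxy)-6-methylbenzene
Conditions: NBS (1.0 equiv), MeCN, 0 °C
Reagents that add atoms: N-bromosuccinimide, O=C1CCC(=O)N1Br
Why: Electrophilic aromatic bromination goes ortho to one acetal oxygen and para to the other, the position between the two oxygens being the more crowded; the two such positions are equivalent by symmetry, so one monobromide should form.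

Step 7
Reactants: 10 1-bromo-2,4-bis(methoxymethoxy)-6-methylbenzene (1.4 equiv); 7 (2E,6E)-10,11-epoxyfarnesyl bromide
Product: 13 3-[(3E,7E)-9-[2,4-bis(methoxymethoxy)-6-methylphenyl]-3,7-dimethylnona-3,7-dien-1-yl]-2,2-dimethyloxirane (racemic), via aryllithium 11 (not isolated), via arylcopper 12 (not isolated)
Conditions: n-BuLi, THF, −78 °C; CuBr·SMe2, −78 to −40 °C; then 7, −78 to 0 °C
Reagents that add atoms: none
Why: Bromine–lithium exchange, transmetalation to monovalent copper and SN2 allylic substitution at the primary carbon: the doubly ortho-substituted arylcopper avoids the tertiary γ-carbon, the E-alkene is retained, the trisubstituted epoxide is inert at these temperatures, and the aryl–CH2 bond forms where the bromine stood.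

Step 8
Reactants: 13 aryl epoxide
Product: 15 (4E,8E)-10-[2,4-bis(methoxymethoxy)-6-methylphenyl]-4,8-dimethyldeca-4,8-dienal, via vicinal diol 14 (not isolated)
Conditions: H5IO6 (1.2 equiv), THF/Et2O, 0 °C, 30 min
Reagents that add atoms: none
Why: Periodic acid opens the epoxide at its tertiary carbon to the vicinal diol and cleaves it in a Malaprade glycol fission, so the epoxide oxygen ends as the aldehyde oxygen and the isopropylidene carbon leaves as acetone; the aryl acetals and the alkenes should tolerate the short cold exposure.

Step 9
Reactants: 15 aldehyde; 16 methyl 2-[bis(2,2,2-trifluoroethoxy)phosphoryl]propanoate (1.3 equiv)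
Product: 18 methyl (2Z,6E,10E)-12-[2,4-bis(methoxymethoxy)-6-methylphenyl]-2,6,10-trimethyldodeca-2,6,10-trienoate, via potassium phosphonate anion 17 (not isolated)
Conditions: 16, KN(SiMe3)2, 18-crown-6, THF, −78 °C; then 15, −78 °C
Reagents that add atoms: none
Why: Still–Gennari variant of the Horner–Wadsworth–Emmons olefination: with the electron-poor bis(trifluoroethyl) phosphonate and a crown-ether-separated potassium ion the adduct eliminates faster than it equilibrates, which should give the Z-trisubstituted enoate (ester cis to the chain).

Step 10
Reactants: 18 bis-MOM Z-enoate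
Product: 19 methyl (2Z,6E,10E)-12-(2,4-dihydroxy-6-methylphenyl)-2,6,10-trimethyldodeca-2,6,10-trienoate
Conditions: p-toluenesulfonic acid monohydrate (p-TsOH·H2O, 0.3 equiv), MeOH, rt to 35 °C
Reagents that add atoms: none
Why: Acid-catalysed acetal exchange with methanol frees both phenols as dimethoxymethane leaves; the methyl ester is degenerate toward methanol, and catalytic acid near room temperature is well short of what protonates the trisubstituted alkenes, so the pyran ring should stay open.

Step 11
Reactants: 19 open-chain farnesyl orcinol ester
Product: 20 methyl (2Z,6E)-9-[(2R)-7-hydroxy-2,5-dimethyl-3,4-dihydro-2H-chromen-2-yl]-2,6-dimethylnona-2,6-dienoate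
Conditions: squalene–hopene cyclase from Alicyclobacillus acidocaldarius, active-site variant chosen from a focused library, E. coli whole cells, citrate buffer pH 6.0, 2-hydroxypropyl-β-cyclodextrin, 30 °C
Reagents that add atoms: none
Why: Proposed new method: the catalytic aspartic acid of the cyclase (Asp376 in the parent enzyme) should protonate C3 of the arene-proximal C2=C3 alkene while the C8a hydroxyl, held over the opposite face, adds to C2, a Markovnikov hydroalkoxylation that forms O1–C2 in concert or through a tightly held tertiary cation. The closest known reaction types are the tocopherol-cyclase closure of prenylated hydroquinones to (R)-chromanols and the Brønsted-acid cyclisations that squalene–hopene cyclase variants run on unnatural polyenes with oxygen nucleophiles as terminators. The pyran ring closes in the 6-endo-trig mode. The configuration at C2, the only new stereocentre, is controlled by the enzyme pocket, which binds one fold of the chain and so presents one face of C2 to the phenol oxygen; the variant giving the (R)-ether is to be picked by chiral HPLC screening against the racemate. The step needs site selectivity (C2=C3 and not the central C3'=C4' alkene, whose protonation would start a polyene cyclisation) and face selectivity, and the substrate helps: only the C8a hydroxyl is ortho to the chain, the enoate alkene is too electron-poor to be protonated, and a hydrogen bond from the ortho hydroxyl to the catalytic acid places the nearest alkene at the proton. At pH 6 and 30 °C a phenol does not protonate an alkene, so no racemic background closure is expected.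

**Compound list**

1 | (2E,6E)-farnesol | CC(C)=CCC/C(C)=C/CC/C(C)=C/CO | starting material
2 | (2E,6E)-farnesyl acetate | CC(C)=CCC/C(C)=C/CC/C(C)=C/COC(C)=O | intermediate
3 | (2E,6E)-10-bromo-11-hydroxy-3,7,11-trimethyldodeca-2,6-dien-1-yl acetate (racemic) | CC(C)(O)C(Br)CC/C(C)=C/CC/C(C)=C/COC(C)=O | intermediate
4 | (2E,6E)-9-(3,3-dimethyloxiran-2-yl)-3,7-dimethylnona-2,6-dien-1-yl acetate (epoxyfarnesyl acetate, racemic, not isolated) | CC1(C)OC1CC/C(C)=C/CC/C(C)=C/COC(C)=O | intermediate
5 | (2E,6E)-9-(3,3-dimethyloxiran-2-yl)-3,7-dimethylnona-2,6-dien-1-ol (10,11-epoxyfarnesol, racemic) | CC1(C)OC1CC/C(C)=C/CC/C(C)=C/CO | intermediate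
6 | (2E,6E)-9-(3,3-dimethyloxiran-2-yl)-3,7-dimethylnona-2,6-dien-1-yl methanesulfonate (racemic, not isolated) | CC1(C)OC1CC/C(C)=C/CC/C(C)=C/COS(C)(=O)=O | intermediate
7 | 3-[(3E,7E)-9-bromo-3,7-dimethylnona-3,7-dien-1-yl]-2,2-dimethyloxirane (10,11-epoxyfarnesyl bromide, racemic) | CC1(C)OC1CC/C(C)=C/CC/C(C)=C/CBr | intermediate
8 | orcinol (5-methylbenzene-1,3-diol) | Cc1cc(O)cc(O)c1 | starting material
9 | 1,3-bis(methoxymethoxy)-5-methylbenzene | COCOc1cc(C)cc(OCOC)c1 | intermediate
10 | 1-bromo-2,4-bis(methoxymethoxy)-6-methylbenzene | COCOc1cc(C)c(Br)c(OCOC)c1 | intermediate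
11 | [2,4-bis(methoxymethoxy)-6-methylphenyl]lithium (not isolated) | [Li]c1c(C)cc(OCOC)cc1OCOC | intermediate
12 | [2,4-bis(methoxymethoxy)-6-methylphenyl]copper, monovalent copper (not isolated) | [Cu]c1c(C)cc(OCOC)cc1OCOC | intermediate
13 | 3-[(3E,7E)-9-[2,4-bis(methoxymethoxy)-6-methylphenyl]-3,7-dimethylnona-3,7-dien-1-yl]-2,2-dimethyloxirane (racemic) | CC1(C)OC1CC/C(C)=C/CC/C(C)=C/Cc1c(C)cc(OCOC)cc1OCOC | intermediate
14 | (6E,10E)-12-[2,4-bis(methoxymethoxy)-6-methylphenyl]-2,6,10-trimethyldodeca-6,10-diene-2,3-diol (racemic, not isolated) | CC(C)(O)C(O)CC/C(C)=C/CC/C(C)=C/Cc1c(C)cc(OCOC)cc1OCOC | intermediate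
15 | (4E,8E)-10-[2,4-bis(methoxymethoxy)-6-methylphenyl]-4,8-dimethyldeca-4,8-dienal | O=CCC/C(C)=C/CC/C(C)=C/Cc1c(C)cc(OCOC)cc1OCOC | intermediate
16 | methyl 2-[bis(2,2,2-trifluoroethoxy)phosphoryl]propanoate (racemic) | COC(=O)C(C)P(=O)(OCC(F)(F)F)OCC(F)(F)F | starting material
17 | potassium salt of the carbanion of 16 (not isolated) | COC(=O)[C-](C)P(=O)(OCC(F)(F)F)OCC(F)(F)F.[K+] | intermediate
18 | methyl (2Z,6E,10E)-12-[2,4-bis(methoxymethoxy)-6-methylphenyl]-2,6,10-trimethyldodeca-2,6,10-trienoate | COC(=O)/C(C)=C\CC/C(C)=C/CC/C(C)=C/Cc1c(C)cc(OCOC)cc1OCOC | intermediate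
19 | methyl (2Z,6E,10E)-12-(2,4-dihydroxy-6-methylphenyl)-2,6,10-trimethyldodeca-2,6,10-trienoate | COC(=O)/C(C)=C\CC/C(C)=C/CC/C(C)=C/Cc1c(C)cc(O)cc1O | intermediate
20 | methyl (2Z,6E)-9-[(2R)-7-hydroxy-2,5-dimethyl-3,4-dihydro-2H-chromen-2-yl]-2,6-dimethylnona-2,6-dienoate | COC(=O)/C(C)=C\CC/C(C)=C/CC[C@]1(C)CCc2c(C)cc(O)cc2O1 | target

**Totals**

Total step count: 11.
Longest linear sequence: 9 steps (steps 1–4 and 7–11, from farnesol); the arene branch is steps 5–6.

**Steps most likely to fail**

Step 11. No variant may turn over the resorcinol substrate, protonation may start at the central alkene and run on into a polyene cyclisation, or the oxygen may add to the wrong face of C2. The fallback uses known chemistry and sets out from 19. Brønsted-acid ring closure with p-toluenesulfonic acid monohydrate (cat., toluene, 50 °C), the standard conversion of ortho-prenyl phenols into 2,2-dialkylchromans, should give the racemic chroman F1. Preparative HPLC on a cellulose tris(3,5-dimethylphenylcarbamate) chiral stationary phase then separates the enantiomers, and the (R)-enantiomer, assigned by comparing its chiroptical data with calculation, is 20, where the route is rejoined.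

Step 10. The acid that cleaves the acetals may also protonate the arene-proximal alkene, so that ring closure without enantiocontrol runs ahead of the enzyme. The fallback sets out from 18 and replaces acetal solvolysis by a protecting-group exchange under aprotic conditions. Et3SiOTf with 2,2′-bipyridyl (CH2Cl2, 0 °C) should convert both aryl methoxymethyl ethers directly into silyl ethers, giving the bis(triethylsilyl) ether F2. Tetrabutylammonium fluoride buffered with acetic acid (THF, 0 °C) then frees the phenols, so that no acid is present once they are unmasked, and the route is rejoined at 19.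

Step 7. The arylmetal may be protonated before it couples, attack may occur at the γ-carbon (SN2′), or alkene geometry may be partly lost. The fallback sets out from 10 and changes the bond construction from copper-mediated substitution to palladium cross-coupling. Bromine–lithium exchange to 11 and a quench with Bu3SnCl should give the aryl tributylstannane F3. A Stille coupling of this stannane with bromide 7 (Pd2(dba)3 as zerovalent palladium source, tri(2-furyl)phosphine, THF/N-methylpyrrolidone, 50 °C) should join the less hindered terminus of the allyl unit with retention of the E-alkene and rejoin the route at 13.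

**Further compounds**

F1 | step 11 | methyl (2Z,6E)-9-(7-hydroxy-2,5-dimethyl-3,4-dihydro-2H-chromen-2-yl)-2,6-dimethylnona-2,6-dienoate (racemic) | COC(=O)/C(C)=C\CC/C(C)=C/CCC1(C)CCc2c(C)cc(O)cc2O1
F2 | step 10 | methyl (2Z,6E,10E)-2,6,10-trimethyl-12-[6-methyl-2,4-bis(triethylsilyloxy)phenyl]dodeca-2,6,10-trienoate | COC(=O)/C(C)=C\CC/C(C)=C/CC/C(C)=C/Cc1c(C)cc(O[Si](CC)(CC)CC)cc1O[Si](CC)(CC)CC
F3 | step 7 | tributyl[2,4-bis(methoxymethoxy)-6-methylphenyl]stannane | CCCC[Sn](CCCC)(CCCC)c1c(C)cc(OCOC)cc1OCOC
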